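**Assumption:** the target has no stereocentre and no configurationally stable axis, so it is one achiral compound and no enantioselective step is needed. The racemic centres of 3–5 are erased on aromatisation.

## Retrosynthetic overview
1. The depside aryl ester C(=O)–O bond is made last. It joins an A-ring acid (O,O-dibenzyl divaric acid) to a B-ring phenol (benzyl 4-benzyloxy-3-hydroxy-2-methoxy-6-propylbenzoate), and one hydrogenolysis then removes all four benzyl groups.
2. The B-ring 3-OH comes from a 3-CHO group by Baeyer–Villiger/Dakin oxidation. The aldehyde comes from C3 formylation of methyl divarate, with O-4 benzylated first and O-2 methylated second.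
3. Both aromatic rings derive from one building block, methyl 2,4-dihydroxy-6-propylbenzoate (methyl divarate).
4. That ring is built by intermolecular Michael addition of dimethyl malonate to (E)-hept-3-en-2-one (key C–C bond), Dieckmann–Claisen closure in the same pot, then oxidative aromatisation.
5. Ring order: the single carbocycle is formed in step 1 and aromatised in step 2, the material is then split into the A and B branches, and no further ring is formed.

## Route

Step 1
Reactants: 1 (E)-hept-3-en-2-one; 2 dimethyl malonate
Product: 4 methyl 2-hydroxy-4-oxo-6-propylcyclohex-2-ene-1-carboxylate (racemic; enol form of the 2,4-dione), via Michael adduct 3 (not isolated)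
Conditions: NaOMe (1.1 equiv), MeOH, rt then reflux, 4 h; then aq HCl to pH 3
Reagents that add atoms: none
Why: Intermolecular Michael addition of sodium malonate to the enone β-carbon forges the key C–C bond, and the methyl-ketone enolate of 3 then closes the six-membered ring by Dieckmann-type Claisen condensation, driven by the stabilised β-dicarbonyl enolate; the two new stereocentres (C1, C6) are racemic and vanish in step 2.

Step 2
Reactants: 4 methyl 2-hydroxy-4-oxo-6-propylcyclohex-2-ene-1-carboxylate
Product: 6 methyl 2,4-dihydroxy-6-propylbenzoate (methyl divarate), via 3-bromo enol 5 (not isolated)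
Conditions: Br2 (1.0 equiv), DMF, 0 °C, 1 h; then 80 °C, 12 h
Reagents that add atoms: none
Why: Oxidative aromatisation by α-bromination of the 1,3-dicarbonyl, thermal dehydrobromination and enolisation is the standard way from dihydroresorcylates to alkylresorcylate esters, and the ester is retained at 80 °C.

Step 3
Reactants: 6 methyl 2,4-dihydroxy-6-propylbenzoate
Product: 7 methyl 2,4-bis(benzyloxy)-6-propylbenzoate
Conditions: BnBr (2.5 equiv), K2CO3 (3 equiv), DMF, 70 °C, 12 h
Reagents that add atoms: benzyl bromide, BrCc1ccccc1
Why: Williamson etherification, in which excess reagent and heat in DMF also alkylate the hydrogen-bonded 2-OH.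

Step 4
Reactants: 7 methyl 2,4-bis(benzyloxy)-6-propylbenzoate
Product: 8 2,4-bis(benzyloxy)-6-propylbenzoic acid
Conditions: KOH (10 equiv), DMSO/H2O 4:1, 100 °C, 8 h; then cold 2 M HCl
Reagents that add atoms: potassium hydroxide, [K+].[OH-]
Why: Saponification with poorly solvated hydroxide in aqueous DMSO overcomes the di-ortho hindrance of the benzoate, and benzyl ethers are inert to base.

Step 5
Reactants: 6 methyl 2,4-dihydroxy-6-propylbenzoate
Product: 10 methyl 3-formyl-2,4-dihydroxy-6-propylbenzoate, via chloro(methoxy)methyl arene 9 (not isolated)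
Conditions: Cl2CHOMe (1.2 equiv), TiCl4 (2.5 equiv), CH2Cl2, −10 °C to rt, 3 h; then ice/1 M HCl; chromatography
Reagents that add atoms: dichloromethyl methyl ether, COC(Cl)Cl; water, O
Why: Rieche formylation (electrophilic aromatic substitution) in which titanium bound to the phenol and ester oxygens delivers the electrophile to C3, the carbon ortho to both hydroxyls and the most nucleophilic site of a β-resorcylate; the minor 5-formyl isomer is separated.

Step 6
Reactants: 10 methyl 3-formyl-2,4-dihydroxy-6-propylbenzoate
Product: 11 methyl 4-(benzyloxy)-3-formyl-2-hydroxy-6-propylbenzoate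
Conditions: BnBr (1.05 equiv), K2CO3 (1.1 equiv), DMF, rt, 16 h
Reagents that add atoms: benzyl bromide, BrCc1ccccc1
Why: Williamson etherification with one equivalent of reagent takes the exposed 4-phenoxide, because the 2-OH is buried between ester and formyl groups and chelated to the ester carbonyl.

Step 7
Reactants: 11 methyl 4-(benzyloxy)-3-formyl-2-hydroxy-6-propylbenzoate
Product: 12 methyl 4-(benzyloxy)-3-formyl-2-methoxy-6-propylbenzoate
Conditions: MeI (5 equiv), K2CO3 (3 equiv), DMF, 45 °C (sealed), 18 h
Reagents that add atoms: iodomethane, CI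
Why: Williamson methylation, in which the small electrophile in excess in a dipolar aprotic solvent alkylates the remaining acidic but crowded phenoxide, and no other nucleophilic site is left.

Step 8
Reactants: 12 methyl 4-(benzyloxy)-3-formyl-2-methoxy-6-propylbenzoate
Product: 14 methyl 4-(benzyloxy)-3-hydroxy-2-methoxy-6-propylbenzoate, via aryl formate 13 (not isolated)
Conditions: mCPBA (1.5 equiv), CH2Cl2, 0 °C to rt, 12 h; aq Na2SO3/NaHCO3 wash; then K2CO3 (0.2 equiv), MeOH, rt, 30 min
Reagents that add atoms: mCPBA, O=C(OO)c1cccc(Cl)c1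
Why: Baeyer–Villiger (Dakin-type) oxidation in which the electron-rich aryl group flanked by two alkoxy groups migrates in preference to hydrogen, and mild methanolysis cleaves the resulting formate without touching the hindered methyl benzoate.

Step 9
Reactants: 14 methyl 4-(benzyloxy)-3-hydroxy-2-methoxy-6-propylbenzoate
Product: 15 4-(benzyloxy)-3-hydroxy-2-methoxy-6-propylbenzoic acid
Conditions: KOH (12 equiv), DMSO/H2O 4:1, argon, 100 °C, 10 h; then cold 2 M HCl
Reagents that add atoms: potassium hydroxide, [K+].[OH-]
Why: Saponification as in step 4; the phenoxide sits meta to the ester carbon and so barely deactivates it, and exclusion of air protects the electron-rich phenoxide.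

Step 10
Reactants: 15 4-(benzyloxy)-3-hydroxy-2-methoxy-6-propylbenzoic acid
Product: 16 benzyl 4-(benzyloxy)-3-hydroxy-2-methoxy-6-propylbenzoate
Conditions: BnBr (1.05 equiv), KHCO3 (1.2 equiv), DMF, 40 °C, 6 h
Reagents that add atoms: benzyl bromide, BrCc1ccccc1
Why: Chemoselective SN2 O-alkylation of the carboxylate, since bicarbonate deprotonates the acid (pKa about 4) but not the phenol (pKa about 10).

Step 11
Reactants: 8 2,4-bis(benzyloxy)-6-propylbenzoic acid; 16 benzyl 4-(benzyloxy)-3-hydroxy-2-methoxy-6-propylbenzoate
Product: 18 benzyl 4-(benzyloxy)-3-{[2,4-bis(benzyloxy)-6-propylbenzoyl]oxy}-2-methoxy-6-propylbenzoate, via mixed trifluoroacetic anhydride 17 (not isolated)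
Conditions: (CF3CO)2O (5 equiv), dry toluene, rt, 4 h
Reagents that add atoms: none
Why: Depside esterification through a mixed anhydride, in which the electron-rich di-ortho-substituted aroyl trifluoroacetate ionises to a linear, sterically undemanding acylium ion that the only free hydroxyl (3-OH of 16) captures.

Step 12
Reactants: 18 benzyl 4-(benzyloxy)-3-{[2,4-bis(benzyloxy)-6-propylbenzoyl]oxy}-2-methoxy-6-propylbenzoate
Product: 19 3-[(2,4-dihydroxy-6-propylbenzoyl)oxy]-4-hydroxy-2-methoxy-6-propylbenzoic acid (target)
Conditions: H2 (1 atm), 10% Pd/C, EtOAc, rt, 3 h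
Reagents that add atoms: none
Why: Catalytic hydrogenolysis removes three benzyl ethers and the benzyl ester under neutral conditions, which leaves the aryl ester intact and avoids base-induced O-3 to O-4 acyl migration; no stereocentre is involved.

## Compound list
1 | (E)-hept-3-en-2-one | CCC/C=C/C(C)=O | starting material
2 | dimethyl malonate | COC(=O)CC(=O)OC | starting material
3 | dimethyl 2-(2-oxoheptan-4-yl)propanedioate (racemic, not isolated) | CCCC(CC(C)=O)C(C(=O)OC)C(=O)OC | intermediate
4 | methyl 2-hydroxy-4-oxo-6-propylcyclohex-2-ene-1-carboxylate (racemic diastereomer/tautomer mixture) | CCCC1CC(=O)C=C(O)C1C(=O)OC | intermediate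
5 | methyl 3-bromo-2-hydroxy-4-oxo-6-propylcyclohex-2-ene-1-carboxylate (racemic, not isolated) | CCCC1CC(=O)C(Br)=C(O)C1C(=O)OC | intermediate
6 | methyl 2,4-dihydroxy-6-propylbenzoate | CCCc1cc(O)cc(O)c1C(=O)OC | intermediate
7 | methyl 2,4-bis(benzyloxy)-6-propylbenzoate | CCCc1cc(OCc2ccccc2)cc(OCc2ccccc2)c1C(=O)OC | intermediate
8 | 2,4-bis(benzyloxy)-6-propylbenzoic acid | CCCc1cc(OCc2ccccc2)cc(OCc2ccccc2)c1C(=O)O | intermediate
9 | methyl 3-[chloro(methoxy)methyl]-2,4-dihydroxy-6-propylbenzoate (titanium-bound, not isolated) | CCCc1cc(O)c(C(Cl)OC)c(O)c1C(=O)OC | intermediate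
10 | methyl 3-formyl-2,4-dihydroxy-6-propylbenzoate | CCCc1cc(O)c(C=O)c(O)c1C(=O)OC | intermediate
11 | methyl 4-(benzyloxy)-3-formyl-2-hydroxy-6-propylbenzoate | CCCc1cc(OCc2ccccc2)c(C=O)c(O)c1C(=O)OC | intermediate
12 | methyl 4-(benzyloxy)-3-formyl-2-methoxy-6-propylbenzoate | CCCc1cc(OCc2ccccc2)c(C=O)c(OC)c1C(=O)OC | intermediate
13 | methyl 4-(benzyloxy)-3-(formyloxy)-2-methoxy-6-propylbenzoate (not isolated) | CCCc1cc(OCc2ccccc2)c(OC=O)c(OC)c1C(=O)OC | intermediate
14 | methyl 4-(benzyloxy)-3-hydroxy-2-methoxy-6-propylbenzoate | CCCc1cc(OCc2ccccc2)c(O)c(OC)c1C(=O)OC | intermediate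
15 | 4-(benzyloxy)-3-hydroxy-2-methoxy-6-propylbenzoic acid | CCCc1cc(OCc2ccccc2)c(O)c(OC)c1C(=O)O | intermediate
16 | benzyl 4-(benzyloxy)-3-hydroxy-2-methoxy-6-propylbenzoate | CCCc1cc(OCc2ccccc2)c(O)c(OC)c1C(=O)OCc1ccccc1 | intermediate
17 | 2,4-bis(benzyloxy)-6-propylbenzoic trifluoroacetic anhydride (not isolated) | CCCc1cc(OCc2ccccc2)cc(OCc2ccccc2)c1C(=O)OC(=O)C(F)(F)F | intermediate
18 | benzyl 4-(benzyloxy)-3-{[2,4-bis(benzyloxy)-6-propylbenzoyl]oxy}-2-methoxy-6-propylbenzoate | CCCc1cc(OCc2ccccc2)cc(OCc2ccccc2)c1C(=O)Oc1c(OCc2ccccc2)cc(CCC)c(C(=O)OCc2ccccc2)c1OC | intermediate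
19 | 3-[(2,4-dihydroxy-6-propylbenzoyl)oxy]-4-hydroxy-2-methoxy-6-propylbenzoic acid | CCCc1cc(O)cc(O)c1C(=O)Oc1c(O)cc(CCC)c(C(=O)O)c1OC | target

## Step count and risks
Total steps: 12.
Longest linear sequence: 10 steps (1, 2, 5, 6, 7, 8, 9, 10, 11, 12).

**Step 11 is the most exposed step.** A di-ortho-substituted acid has to acylate a phenol flanked by OMe and OBn, and the phenol may simply be trifluoroacetylated.
- The fallback sets out from 8 and comes back at 18. It activates both partners separately under non-acidic conditions instead of relying on an acylium ion.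
- Acid 8 is treated with Ghosez's reagent (1-chloro-N,N,2-trimethylprop-1-en-1-amine, CH2Cl2, 0 °C to rt). This gives 2,4-bis(benzyloxy)-6-propylbenzoyl chloride F1.
- Phenol 16 is deprotonated with NaH in THF at 0 °C to sodium 6-(benzyloxy)-3-[(benzyloxy)carbonyl]-2-methoxy-4-propylphenolate F2.
- The two solutions are combined and warmed to 40 °C to give 18.

**Step 5 is second.** Its C3/C5 regioselectivity rests on the substrate's electronic bias only, and step 6 then needs a second selectivity.
- The fallback sets out from 6 and comes back at 11, so it bypasses both steps 5 and 6.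
- The non-chelated 4-OH of 6 is benzylated first (BnBr 1.05 equiv, K2CO3, acetone, reflux). This gives methyl 4-(benzyloxy)-2-hydroxy-6-propylbenzoate F3.
- A Casnati–Skattebøl ortho-formylation follows (MgCl2, Et3N, paraformaldehyde, MeCN, reflux). It delivers formaldehyde inside the magnesium phenoxide to the only free ortho carbon, C3.
- This forms the salicyl alcohol methyl 4-(benzyloxy)-2-hydroxy-3-(hydroxymethyl)-6-propylbenzoate F4. A second formaldehyde oxidises it in situ by hydride transfer to 11.

**Step 9 is third.** Hydroxide must reach a carbonyl shielded by OMe and propyl in a substrate that is an air-sensitive phenoxide at 100 °C.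
- The fallback sets out from 14 and comes back at 15. It gives up attack at the carbonyl altogether.
- The O–CH3 bond of the ester is cleaved by SN2 dealkylation with LiI (5 equiv) in refluxing pyridine under argon, followed by cold dilute HCl. This reaction is insensitive to hindrance at the acyl carbon and is faster for the ester methyl than for the aryl methyl ether.
- This fallback makes no new compound (F0).

## Further compounds
F1 | step 11 | 2,4-bis(benzyloxy)-6-propylbenzoyl chloride | CCCc1cc(OCc2ccccc2)cc(OCc2ccccc2)c1C(=O)Cl
F2 | step 11 | sodium 6-(benzyloxy)-3-[(benzyloxy)carbonyl]-2-methoxy-4-propylphenolate | CCCc1cc(OCc2ccccc2)c([O-])c(OC)c1C(=O)OCc1ccccc1.[Na+]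
F3 | step 5 | methyl 4-(benzyloxy)-2-hydroxy-6-propylbenzoate | CCCc1cc(OCc2ccccc2)cc(O)c1C(=O)OC
F4 | step 5 | methyl 4-(benzyloxy)-2-hydroxy-3-(hydroxymethyl)-6-propylbenzoate | CCCc1cc(OCc2ccccc2)c(CO)c(O)c1C(=O)OC
F0 | step 9 | none | none
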